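(The runs were computed from invented constants.)

The cedar run still held 27% target at 10.0 min and the birch run held 21% at 60.0 min, and after those readings each fell. Call the time of that last reading on the plateau the edge time; it is read from scattered readings.

| setting | birch | cedar | Tuesday's | Thursday's | Sunday's |
|---|---|---|---|---|---|
| substrate | 1.5 M | 2.2 M | 3.0 M | 3.0 M | 3.0 M |
| gas | 130 mM (held) | 130 mM (held) | 130 mM (held) | 130 mM (held) | 130 mM (held) |
| temperature | −10 °C | 10 °C | 25 °C |  | −5 °C |
| remark | run made earlier | run made earlier |  | at −5 °C until 6.0 min, from then on at 25 °C |  |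
| time |  |  | 30 min | 30 min | 30 min |

| birch: time / min | birch: target / % | cedar: time / min | cedar: target / % |
|---|---|---|---|
| 15.0 | 12 | 6.00 | 27 |
| 30.0 | 23 | 10.0 | 27 |
| 50.0 | 22 | 15.0 | 20 |
| 60.0 | 21 | 25.0 | 4 |
| 120 | 6 | 40.0 | 1 |
| 240 | 1 | 80.0 | 2 |

(readings scatter by 2 percentage points)

- which flask leads in amount of target, in percent of the substrate charged ("all alike" within 1.5 percentage points) (Tuesday's / Thursday's / Sunday's / all alike)
- how much target is there at the end, in percent of the substrate charged: Tuesday's
- how much target is there at the end, in percent of the substrate charged: Thursday's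
- how much target is there at the end, in percent of the substrate charged: Sunday's

- at the start none of reagent is dissolved
- on the list of suspects stand: substrate + reagent <-> target; substrate + reagent <-> isomer of the product; gas <-> reagent; reagent + target -> over-reaction product; reagent <-> dormant form

Which flask should you charge next? Decide it with a count, which is my own reckoning. Divide the time spent at a temperature by the edge time there, and add up the stages. At a count of 4.00 the birch run reads 1% and the cedar run reads 1%, though their charges differ. The gas is held alike in both, so I treat the loss of target as pseudo-first-order and keep the charge out of the count.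

Let the logarithm of the edge time run straight with temperature through the two runs, and carry the line on past the cedar run for the warm stage. That gives 38.3 min at −5 °C and 2.61 min at 25 °C.

Sunday's count, its time over its edge time 0.783, stands below one. The cedar run was already on its plateau at 0.600, so I expect Sunday's between 21% and 27%. Tuesday's count is 11.5. Thursday's cold hold adds 0.157, and its total is 9.36. Both lie above 4, and the cedar run's last readings, at counts of 4 and 8.00, are 1% and 2%. So keep the charge, keep the cold and drop the warm stage.

The forecast gives Sunday's 20% (from 12% to 27%), Tuesday's 1.2% and Thursday's 1.2%, with Sunday's leading. Its ground differs from mine: “It collapses once delivered reagent reaches about 0.75 of the substrate”. It sets delivered reagent against the substrate, and my count does not.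

Sunday's leads with 23.1%, against 2.44% for Tuesday's and 3.18% for Thursday's. Changing only the charge of the birch run to Tuesday's leaves its last target at 2.03%, where it stood at 2.03%. Sunday's count of 0.783 has room: going later, its target has moved by 5 points first at 52.9 min, a count of 1.38.

    substrate + reagent ⇌ target (K = 9.20 M⁻¹, k = 0.0663 M⁻¹ s⁻¹, Ea = 69.0 kJ mol⁻¹, ΔH = −59.0 kJ mol⁻¹)
    substrate + reagent ⇌ isomer of the product (K = 19.1 M⁻¹, k = 0.0294 M⁻¹ s⁻¹, Ea = 53.0 kJ mol⁻¹, ΔH = −65.0 kJ mol⁻¹)
    gas ⇌ reagent, rate k3*(csat - [reagent]) (kL = 2.35 s⁻¹)
    reagent + target → over-reaction product (k = 0.0436 M⁻¹ s⁻¹, Ea = 55.0 kJ mol⁻¹)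
    reagent ⇌ dormant form (K = 37.0, k = 0.0161 s⁻¹, Ea = 88.0 kJ mol⁻¹, ΔH = −79.0 kJ mol⁻¹)
    (constants at 25 °C)

Read Thursday's flask at 8.0 min instead. Its count is 0.923, below one, so the plateau is expected there too. The computed target is 24.5%.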